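**Remarks on the chemistry (assumptions)**
- The target has no stereogenic centre and no stereogenic double bond (both olefins end in CMe2). It is achiral, so "the single enantiomer" is the compound itself and the task is one of regiochemistry.
- Intermediates 8 and 13 carry stereocentres that are destroyed in step 6. They are carried as mixtures and their SMILES are written without descriptors.
- LDA and LiHMDS are used as commercial solutions; 5 is taken as a catalogue compound.
- Ring carbons are called C1–C6 (C1 bears CO2Me). Positions of the open polyketide chain are called k1–k9 (k1 = ester carbon, k9 = benzylic CH2).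

## Analysis of the target

Target 16 is a hexasubstituted benzene (ring A: C1 CO2Me, C2 OH, C3 prenyl, C4 OH, C5 prenyl, C6 CH2CH2Ph) joined through an ethylene bridge to an unsubstituted phenyl ring. It is a doubly C-prenylated dihydrostilbene-2-carboxylate with no stereocentres.

The sensitive groups are:
- two trisubstituted olefins, each ortho to a free phenol, which acid closes to 2,2-dimethylchromans and which rule out late hydrogenation or strong electrophiles;
- an electron-rich resorcinol;
- a methyl ester wedged between the hydrogen-bonded C2–OH and the C6 side chain.

The difficulty is regiochemical. No ring CH is left, C3 and C5 carry the same group in different surroundings, and C5 lies between C4–OH and the phenethyl-bearing C6. On the finished arene nothing controls C- versus O-prenylation, C3 versus C5, or mono- versus bis-alkylation.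

The feature that invites the strategy is the 1,3-relation of the oxygens at C2 and C4 with the carboxyl on C1. Ring A C1–C6 maps onto k2–k7 of a 3,5,7-trioxo-9-phenylnonanoate (hydrocinnamoyl starter plus three acetate units). The ring bond C1–C6 is the k2–k7 aldol bond of the biosynthesis. The prenyl-bearing carbons C3 and C5 are k4 and k6, the two chain methylenes that sit between two carbonyl groups. On the open chain these two carbons are told apart by connectivity alone, so the plan is to prenylate the chain and then fold it biomimetically.

## Retrosynthetic reasoning

**16 ⇒ 15 (ring bond C1–C6 = k2–k7).** The arene is opened at the bond the biosynthesis makes, giving the fully substituted triketo ester 15. This cut removes the whole regiochemical problem of ring A in one operation. The forward step must be a k2→k7 aldol closure, dehydration and aromatisation, without Claisen closure or lactonisation.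

**15 ⇒ 14 ⇒ 13 (ester C–O bond at k1).** The k1–k3 β-keto ester is masked as the dioxinone ring of 13. Thermal cycloreversion gives acylketene 14, and the alcohol that supplies the ester methyl captures it. The mask survives the strong bases used earlier and is removed by heat alone. It delivers the hindered methyl ester without esterifying a 2,6-disubstituted benzoic acid.

**13 ⇒ 8 + 10 (chain bond k6–k7).** The phenethyl ketone is attached last, by acylating dianion 11 of keto-dioxinone 8 with the N-methoxy-N-methylamide 10. The cut is placed here because k6 is the last-formed and most reactive carbanion of 11, so the site of bond formation is not in doubt. The chelated adduct 12 prevents over-addition and proton-transfer quenching. Amide 10 comes in one step from acid chloride 9.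

**8 ⇒ 4 + 6 (chain bond k4–k5).** γ-Acylation of dienolate 7 (from dioxinone 4) with acid chloride 6 forms this bond. Acid chloride 6 brings k5, k6 and the future C5 prenyl group as one homoprenyl unit, so no separate alkylation at k6 is needed. 6 comes from acid 5.

**4 ⇒ 1 + 2 (bond between k4 and its prenyl CH2).** The future C3 prenyl group is attached by γ-alkylation of dienolate 3 of the commercial dioxinone 1 with prenyl bromide 2. At this stage k4 is the only nucleophilic carbon in the molecule.

Both prenyl groups are therefore attached to chain carbons before ring A exists, and no protecting group is needed.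

## Alternatives that were turned down

**Alternative 1: late double C-prenylation (the textbook route).** The disconnection is the two aryl–CH2 bonds at C3 and C5. The forward key step would be treatment of methyl 2,4-dihydroxy-6-(2-phenylethyl)benzoate A1 with 2 and base, or acid-mediated Friedel–Crafts prenylation. It was turned down for these reasons:
- The phenoxides of A1 are ambident and the C4 oxygen is the most nucleophilic site, so O-prenyl ethers are expected.
- C-attack can occur at C3 or C5, and the first prenyl group makes the ring more reactive, so mono-, bis- and gem-dialkylated dearomatised products would form together.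
- Acidic variants close the ortho-prenyl phenols to chromans.
- C5 must be alkylated next to the phenethyl chain, and nothing in A1 favours it.
- A1 itself needs about three steps, and the key step would build no bond of ring A.

**Alternative 2: double aromatic Claisen rearrangement.** The same two aryl–C bonds would be formed by [3,3] shifts of the bis(1,1-dimethylallyl) ether A2, made from A1. Each shift inverts the allyl unit and gives a normal prenyl group ortho to its oxygen. It was turned down for these reasons:
- A2 needs tertiary ether formation on both phenols, including the C2–OH that is hydrogen-bonded to and flanked by the ester. In practice this means 1,1-dimethylpropargylation and semi-hydrogenation, done twice, so four to five steps after A1.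
- The C4–O allyl group has two free ortho positions and should prefer the less hindered C3. The C2–O group then has no free ortho carbon and can reach C5 only by a further Cope shift, which would deliver a reverse prenyl group.
- The temperatures needed favour chroman formation.

**Alternative 3: Diels–Alder benzannulation.** The disconnection is the ring bonds C1–C2 and C5–C6. The forward key step would be [4+2] cycloaddition of the diprenylated 1-methoxy-1,3-bis(trimethylsilyloxy)diene A3 with alkynoate A4, then elimination and desilylation. This is convergent and the polarity match gives the right regiochemistry on paper. It was turned down for these reasons: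
- A4 is a β-alkyl alkynoate and a weak dienophile.
- A3 is a tetrasubstituted diene, and both new bonds would join hindered carbons (ketene-acetal carbon to the ester-bearing alkyne carbon, prenyl-bearing terminus to the phenethyl-bearing carbon).
- Forcing thermal conditions invite silyl transfer and decomposition of the ketene acetal.
- Lewis acids open stepwise Michael pathways that lose regiocontrol.
- A3 needs three enolate steps from methyl acetoacetate and its double-bond geometry is not controlled, so nothing is saved.

Key step: step 6

## Route

Step 1
Reactants: 1 2,2,6-trimethyl-4H-1,3-dioxin-4-one; 2 1-bromo-3-methylbut-2-ene (prenyl bromide)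
Product: 4 2,2-dimethyl-6-(4-methylpent-3-en-1-yl)-4H-1,3-dioxin-4-one, via parent lithium dienolate 3 (not isolated)
Conditions: LDA (1.1 equiv), THF, −78 °C; DMPU, 2 (1.2 equiv), −78 → −40 °C
Reagents that add atoms: 1-bromo-3-methylbut-2-ene (2), CC(C)=CCBr
Why: Kinetic deprotonation of the C6 methyl group gives the cross-conjugated dienolate 3, which should react with a reactive allylic bromide at its γ-carbon in the presence of DMPU (vinylogous enolate γ-alkylation). SN2 attack at the primary carbon of 2 gives the linear prenyl unit; no stereocentre is formed.

Step 2
Reactants: 5 5-methylhex-4-enoic acid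
Product: 6 5-methylhex-4-enoyl chloride
Conditions: (COCl)2 (1.2 equiv), DMF (cat.), CH2Cl2, 0 °C → rt; concentrate, use crude
Reagents that add atoms: oxalyl chloride, O=C(Cl)C(=O)Cl
Why: DMF-catalysed acid chloride formation. At 0 °C with the gases leaving the flask, the trisubstituted olefin should survive the brief contact with HCl.

Step 3
Reactants: 4 2,2-dimethyl-6-(4-methylpent-3-en-1-yl)-4H-1,3-dioxin-4-one; 6 5-methylhex-4-enoyl chloride
Product: 8 6-(2,10-dimethyl-6-oxoundeca-2,9-dien-5-yl)-2,2-dimethyl-4H-1,3-dioxin-4-one, via substituted lithium dienolate 7 (not isolated)
Conditions: 4 (2.0 equiv), LiHMDS (2.0 equiv), THF, −78 °C; 6 (1.0 equiv), −78 → −40 °C; AcOH, aq. NH4Cl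
Reagents that add atoms: none
Why: γ-C-Acylation of a dioxinone lithium dienolate by an acid chloride (vinylogous crossed Claisen condensation) forms the k4–k5 bond. The second equivalent of 7 takes up the acidic k4 proton of the product and is recovered as 4; the k4 stereocentre forms racemic and is erased in step 6.

Step 4
Reactants: 9 3-phenylpropanoyl chloride
Product: 10 N-methoxy-N-methyl-3-phenylpropanamide
Conditions: MeNHOMe·HCl (1.1 equiv), Et3N (2.2 equiv), CH2Cl2, 0 °C → rt
Reagents that add atoms: N,O-dimethylhydroxylamine hydrochloride, CNOC.Cl
Why: Standard acylation of an amine by an acid chloride, giving an acyl donor with no acidic N–H that forms a stable chelated adduct in step 5.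

Step 5
Reactants: 8 6-(2,10-dimethyl-6-oxoundeca-2,9-dien-5-yl)-2,2-dimethyl-4H-1,3-dioxin-4-one; 10 N-methoxy-N-methyl-3-phenylpropanamide
Product: 13 2,2-dimethyl-6-[2-methyl-7-(3-methylbut-2-en-1-yl)-6,8-dioxo-10-phenyldec-2-en-5-yl]-4H-1,3-dioxin-4-one, via dilithium dianion 11 (not isolated), via lithium hemiaminal adduct 12 (not isolated)
Conditions: LDA (2.2 equiv), THF, −78 → −40 °C; 10 (1.2 equiv), −78 → −20 °C; sat. aq. NH4Cl; use without chromatography on basic media
Reagents that add atoms: none
Why: LDA removes first the doubly activated k4–H and then a k6–H; the last-formed carbanion k6 of dianion 11 is the most nucleophilic site and should add to the N-methoxy-N-methylamide (dianion Claisen condensation of a β-dicarbonyl system). Adduct 12 holds the new ketone as a chelate until work-up, so neither over-addition nor quenching of 11 by the acidic product occurs; the k4/k6 stereocentres are uncontrolled and irrelevant.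

Step 6
Reactants: 13 2,2-dimethyl-6-[2-methyl-7-(3-methylbut-2-en-1-yl)-6,8-dioxo-10-phenyldec-2-en-5-yl]-4H-1,3-dioxin-4-one
Product: 16 methyl 2,4-dihydroxy-3,5-bis(3-methylbut-2-en-1-yl)-6-(2-phenylethyl)benzoate, via acylketene 14 (not isolated), via triketo ester 15 (not isolated)
Conditions: MeOH (10 equiv), PhMe, 110 °C (sealed tube); cool; Cs2CO3 (0.5 equiv, catalytic base), MeOH, 0 °C → rt; AcOH quench
Reagents that add atoms: methanol, CO
Why: Above about 100 °C the dioxinone of 13 should undergo retro-hetero-Diels–Alder cleavage to acylketene 14, which methanol captures at the ketene carbon to give triketo ester 15, the tetraketide of the biosynthesis with both prenyl groups already on k4 and k6. Carbonate then enolises k2, the only unsubstituted doubly activated methylene, and this carbon adds to the k7 ketone in a 6-exo-trig aldol closure (6-enolendo-exo-trig for the k2=k3 enol) that forms ring bond C1–C6; loss of water and two enolisations give the benzene ring. The closest known reaction type is thermolysis of diketo-dioxinones in the presence of an alcohol followed by base-mediated aldol aromatisation to resorcylate esters, the laboratory copy of the C2→C7 folding of stilbenecarboxylates. No stereocentre is formed, and the two sp3 centres of 13 become sp2 ring atoms, so every diastereomer and tautomer converges on 16. The step needs k2→k7 aldol closure to win over Claisen closure k6→k1, lactonisation of a k5 enol oxygen onto k1, and the reverse aldol k8→k3. This is secured because k6 is tertiary and its Claisen closure would give a quaternary carbon that cannot aromatise and can revert, k8 is activated by one carbonyl only and is not enolised by carbonate, excess methanol outruns internal O-capture of the ketene, and aromatisation makes the desired path irreversible. The positions of all six ring substituents follow from chain connectivity alone, and the mild acetic acid quench should avoid chroman formation from the ortho-prenyl phenols.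

## Compound list

1 | 2,2,6-trimethyl-4H-1,3-dioxin-4-one | CC1=CC(=O)OC(C)(C)O1 | starting material
2 | 1-bromo-3-methylbut-2-ene (prenyl bromide) | CC(C)=CCBr | starting material
3 | lithium dienolate of 1 (lithium 2,2-dimethyl-6-methylidene-6H-1,3-dioxin-4-olate) | C=C1C=C(O[Li])OC(C)(C)O1 | intermediate (not isolated)
4 | 2,2-dimethyl-6-(4-methylpent-3-en-1-yl)-4H-1,3-dioxin-4-one | CC(C)=CCCC1=CC(=O)OC(C)(C)O1 | intermediate
5 | 5-methylhex-4-enoic acid | CC(C)=CCCC(=O)O | starting material
6 | 5-methylhex-4-enoyl chloride | CC(C)=CCCC(=O)Cl | intermediate
7 | lithium dienolate of 4 | CC(C)=CCC=C1C=C(O[Li])OC(C)(C)O1 | intermediate (not isolated)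
8 | 6-(2,10-dimethyl-6-oxoundeca-2,9-dien-5-yl)-2,2-dimethyl-4H-1,3-dioxin-4-one (racemic) | CC(C)=CCC(C(=O)CCC=C(C)C)C1=CC(=O)OC(C)(C)O1 | intermediate
9 | 3-phenylpropanoyl chloride | O=C(Cl)CCc1ccccc1 | starting material
10 | N-methoxy-N-methyl-3-phenylpropanamide | CON(C)C(=O)CCc1ccccc1 | intermediate
11 | dilithium dianion of 8 | CC(C)=CCC(=C1C=C(O[Li])OC(C)(C)O1)C(O[Li])=CCC=C(C)C | intermediate (not isolated)
12 | lithium hemiaminal adduct of 11 and 10 | CC(C)=CCC(=C1C=C(O[Li])OC(C)(C)O1)C(=O)C(CC=C(C)C)C(O[Li])(N(C)OC)CCc1ccccc1 | intermediate (not isolated)
13 | 2,2-dimethyl-6-[2-methyl-7-(3-methylbut-2-en-1-yl)-6,8-dioxo-10-phenyldec-2-en-5-yl]-4H-1,3-dioxin-4-one (mixture of diastereomers and enol tautomers) | CC(C)=CCC(C(=O)C(CC=C(C)C)C(=O)CCc1ccccc1)C1=CC(=O)OC(C)(C)O1 | intermediate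
14 | 4,6-bis(3-methylbut-2-en-1-yl)-9-phenylnon-1-ene-1,3,5,7-tetrone (acylketene) | O=C=CC(=O)C(CC=C(C)C)C(=O)C(CC=C(C)C)C(=O)CCc1ccccc1 | intermediate (not isolated)
15 | methyl 4,6-bis(3-methylbut-2-en-1-yl)-3,5,7-trioxo-9-phenylnonanoate | COC(=O)CC(=O)C(CC=C(C)C)C(=O)C(CC=C(C)C)C(=O)CCc1ccccc1 | intermediate (not isolated)
16 | methyl 2,4-dihydroxy-3,5-bis(3-methylbut-2-en-1-yl)-6-(2-phenylethyl)benzoate | COC(=O)c1c(O)c(CC=C(C)C)c(O)c(CC=C(C)C)c1CCc1ccccc1 | target

## Step count and risk

Total step count: 6. Longest linear sequence: 4 steps (steps 1, 3, 5, 6). No protecting group is used.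

**Step 6 (key step).** Three processes may interfere:
- internal capture of the acylketene by an enol oxygen (pyrone formation), or base-free aldol closure onto the intact dioxinone before cycloreversion;
- retro-Claisen fragmentation of the 2-substituted 1,3-diketone units by methoxide during the base stage;
- acid-promoted closure of an ortho-prenyl phenol to a chroman at work-up.

Fallback, from 13 to 16: aromatise first and open the ring afterwards. Treating 13 with Cs2CO3 in THF at room temperature should give, by aldol closure of the dioxinone C5 onto the k7 ketone, 7-hydroxy-2,2-dimethyl-6,8-bis(3-methylbut-2-en-1-yl)-5-(2-phenylethyl)-4H-1,3-benzodioxin-4-one F1. Opening F1 with NaOMe in MeOH at 60 °C should then give 16.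

**Step 5.** Acylation at the secondary dianion carbon may be slow, so proton transfer or attack of the dianion on a dioxinone carbonyl could compete. Fallback, from 8 to 13: add the same dianion to 3-phenylpropanal at −78 °C (aldol addition, fast even at hindered carbanions) to give 6-[8-hydroxy-2-methyl-7-(3-methylbut-2-en-1-yl)-6-oxo-10-phenyldec-2-en-5-yl]-2,2-dimethyl-4H-1,3-dioxin-4-one F2. Oxidise F2 with Dess–Martin periodinane in CH2Cl2 to 13.

**Step 3.** The γ-substituted dienolate may undergo O-acylation or acylation at ring C5 instead of at the hindered γ-carbon. Fallback, from 1 to 8 (also bypasses step 1): acylate the unsubstituted dienolate of 1 (LiHMDS, THF, −78 °C) with 6 to give 2,2-dimethyl-6-(6-methyl-2-oxohept-5-en-1-yl)-4H-1,3-dioxin-4-one F3. Then C-prenylate the active methylene between the ring and the ketone with 2 (K2CO3, acetone) to reach 8.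

**Step 1.** Alkylation at ring C5, double alkylation, or decomposition of the dienolate on warming may lower the yield. Fallback, from 6 to 4: acylate 2,2-dimethyl-1,3-dioxane-4,6-dione (Meldrum's acid) with 6 (pyridine, CH2Cl2, 0 °C) to give 5-(1-hydroxy-5-methylhex-4-en-1-ylidene)-2,2-dimethyl-1,3-dioxane-4,6-dione F4. Heating F4 with excess acetone in toluene should give 4 through the acylketene and its hetero-Diels–Alder capture by acetone.

## Further compounds

F1 | step 6 | 7-hydroxy-2,2-dimethyl-6,8-bis(3-methylbut-2-en-1-yl)-5-(2-phenylethyl)-4H-1,3-benzodioxin-4-one | CC1(C)OC(=O)c2c(CCc3ccccc3)c(CC=C(C)C)c(O)c(CC=C(C)C)c2O1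
F2 | step 5 | 6-[8-hydroxy-2-methyl-7-(3-methylbut-2-en-1-yl)-6-oxo-10-phenyldec-2-en-5-yl]-2,2-dimethyl-4H-1,3-dioxin-4-one (mixture of diastereomers) | CC(C)=CCC(C(=O)C(CC=C(C)C)C(O)CCc1ccccc1)C1=CC(=O)OC(C)(C)O1
F3 | step 3 | 2,2-dimethyl-6-(6-methyl-2-oxohept-5-en-1-yl)-4H-1,3-dioxin-4-one | CC(C)=CCCC(=O)CC1=CC(=O)OC(C)(C)O1
F4 | step 1 | 5-(1-hydroxy-5-methylhex-4-en-1-ylidene)-2,2-dimethyl-1,3-dioxane-4,6-dione | CC(C)=CCCC(O)=C1C(=O)OC(C)(C)OC1=O
A1 | alternative 1 | methyl 2,4-dihydroxy-6-(2-phenylethyl)benzoate | COC(=O)c1c(O)cc(O)cc1CCc1ccccc1
A2 | alternative 2 | methyl 2,4-bis[(2-methylbut-3-en-2-yl)oxy]-6-(2-phenylethyl)benzoate | COC(=O)c1c(OC(C)(C)C=C)cc(OC(C)(C)C=C)cc1CCc1ccccc1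
A3 | alternative 3 | 1-methoxy-7-methyl-2-(3-methylbut-2-en-1-yl)-1,3-bis(trimethylsilyloxy)octa-1,3,6-triene (double-bond geometry not controlled) | COC(O[Si](C)(C)C)=C(CC=C(C)C)C(O[Si](C)(C)C)=CCC=C(C)C
A4 | alternative 3 | methyl 5-phenylpent-2-ynoate | COC(=O)C#CCCc1ccccc1
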